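**Retrosynthetic overview**

- Atom labels and the feature used: the prenyl-bearing bridgeheads are C1 and C5, the bridge C2–C3–C4 is the enolised β-diketone with the aroyl group on C3, C9 is the one-carbon ketone bridge, and the second three-carbon bridge is C6 (CH2), C7 (CH carrying geranyl) and C8 (CMe2). Ring A is C1–C8–C7–C6–C5–C9 and ring B is C1–C2–C3–C4–C5–C9. The plan rests on the C1–C8 bond: C1 is an enol carbon of a phloroglucinol-derived ring B and C8 is a gem-dimethyl carbon, so C8 can serve as a tertiary cation and C1 as its nucleophile.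
- Disconnection 1 (last ring, step 14): C1–C8, closing ring A by acid-triggered cation–olefin cyclisation of a monocyclic, dearomatised ring B that carries the C6–C7–C8 chain on C5 (isopropenyl as latent C8 cation) and a methyl enol ether at C9.
- Disconnection 2 (step 12): C5–C6, by alkylative dearomatisation of a symmetric 3,5-diprenyl aroylphloroglucinol with an enantiopure primary triflate whose C7 centre comes from an Evans dienolate geranylation.
- Disconnection 3: the aroylphloroglucinol from phloroglucinol tris(MOM ether) by three directed ortho-lithiations (prenyl, prenyl, silyl-protected 3,4-dihydroxybenzoyl). Ring order: ring B is the phloroglucinol ring, ring A is closed in step 14, and desilylation ends the route.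

Key step: step 14

Remark: enolised compounds are written as one tautomer and descriptors refer to it (4R in 25 versus 4S in 26 is a change of CIP priority, not of configuration); (R)-4-benzyl-1,3-oxazolidin-2-one and 3-methylbut-2-enoyl chloride are taken as two further commercial materials; which of the two C5 epimers formed in step 12 is 25 is to be confirmed by NOE on 29 after ring closure.

**Route**

Step 1
Reactants: 1 phloroglucinol
Product: 2 1,3,5-tris(methoxymethoxy)benzene
Conditions: MOMCl, i-Pr2NEt, CH2Cl2/DMF, 0 °C → rt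
Reagents that add atoms: chloromethyl methyl ether, COCCl
Why: Williamson-type O-alkylation of all three phenols with the hard electrophile MOMCl should give the tris-acetal, which masks the acidic hydroxyls and supplies the directing groups for the ring lithiations that follow.

Step 2
Reactants: 2 1,3,5-tris(methoxymethoxy)benzene; 3 prenyl bromide
Product: 5 1,3,5-tris(methoxymethoxy)-2-(3-methylbut-2-enyl)benzene, via aryllithium 4 (not isolated)
Conditions: n-BuLi, THF, 0 °C; then CuI (10 mol %), 3, −78 °C → rt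
Reagents that add atoms: none
Why: Directed ortho-metalation between two MOM ethers gives aryllithium 4, and copper-catalysed allylic substitution (SN2) on prenyl bromide at its unsubstituted terminus should deliver the C-prenyl arene without the O-alkylation and over-alkylation of direct phenol prenylation.

Step 3
Reactants: 5 1,3,5-tris(methoxymethoxy)-2-(3-methylbut-2-enyl)benzene; 3 prenyl bromide
Product: 7 1,3,5-tris(methoxymethoxy)-2,4-bis(3-methylbut-2-enyl)benzene, via aryllithium 6 (not isolated)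
Conditions: n-BuLi, THF, 0 °C; then CuI (10 mol %), 3, −78 °C → rt
Reagents that add atoms: none
Why: A second directed ortho-metalation, at either of the two equivalent positions still lying between two MOM ethers and faster than lateral metalation of the prenyl methylene, followed by the same copper-catalysed SN2 prenylation should give the 2,4-diprenyl arene as one regioisomer.

Step 4
Reactants: 8 3,4-dihydroxybenzoic acid
Product: 10 3,4-bis(tert-butyldimethylsilyloxy)benzoic acid, via silyl ester 9 (not isolated)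
Conditions: TBSCl (3.3 equiv), imidazole, DMF, rt; then AcOH/THF/H2O, rt
Reagents that add atoms: tert-butyldimethylsilyl chloride, CC(C)(C)[Si](C)(C)Cl
Why: Exhaustive silylation followed by hydrolysis of the silyl ester, which is far more labile than an aryl silyl ether, in aqueous acetic acid should leave the two phenol silyl ethers in place.

Step 5
Reactants: 10 3,4-bis(tert-butyldimethylsilyloxy)benzoic acid
Product: 11 3,4-bis(tert-butyldimethylsilyloxy)benzoyl chloride
Conditions: (COCl)2, DMF (cat.), CH2Cl2, 0 °C → rt; concentrate, use crude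
Reagents that add atoms: oxalyl chloride, ClC(=O)C(Cl)=O
Why: Acid chloride formation through the Vilsmeier-type chloroiminium species from oxalyl chloride and catalytic DMF runs at or below room temperature, which aryl TBS ethers tolerate.

Step 6
Reactants: 7 1,3,5-tris(methoxymethoxy)-2,4-bis(3-methylbut-2-enyl)benzene; 11 3,4-bis(tert-butyldimethylsilyloxy)benzoyl chloride
Product: 13 [3,4-bis(tert-butyldimethylsilyloxy)phenyl][2,4,6-tris(methoxymethoxy)-3,5-bis(3-methylbut-2-enyl)phenyl]methanone, via aryllithium 12 (not isolated)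
Conditions: n-BuLi, THF, 0 °C; then cannulate into 11, THF, −78 → 0 °C
Reagents that add atoms: none
Why: Directed ortho-metalation at the last free ring position, again between two MOM ethers, and acylation of the aryllithium by inverse addition to the acid chloride should stop at the ketone because the di-ortho-substituted benzophenone is shielded against a second addition.

Step 7
Reactants: 13 [3,4-bis(tert-butyldimethylsilyloxy)phenyl][2,4,6-tris(methoxymethoxy)-3,5-bis(3-methylbut-2-enyl)phenyl]methanone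
Product: 14 [3,4-bis(tert-butyldimethylsilyloxy)phenyl][2,4,6-trihydroxy-3,5-bis(3-methylbut-2-enyl)phenyl]methanone
Conditions: HCl (0.5 M in MeOH), THF, rt
Reagents that add atoms: none
Why: Acid-catalysed transacetalisation to methanol removes the three aryl MOM ethers, which are activated by the ortho or para ketone, whereas aryl TBS ethers resist dilute methanolic HCl and the ortho-prenyl phenols should not close to chromans at room temperature.

Step 8
Reactants: 15 (R)-4-benzyl-1,3-oxazolidin-2-one; 16 3-methylbut-2-enoyl chloride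
Product: 18 (4R)-4-benzyl-3-(3-methylbut-2-enoyl)-1,3-oxazolidin-2-one, via lithiated oxazolidinone 17 (not isolated)
Conditions: n-BuLi, THF, −78 °C; then 16, −78 → 0 °C
Reagents that add atoms: none
Why: N-Acylation of the lithiated Evans oxazolidinone with the acid chloride at −78 °C is the standard way to the enoyl imide.

Step 9
Reactants: 18 (4R)-4-benzyl-3-(3-methylbut-2-enoyl)-1,3-oxazolidin-2-one; 19 geranyl bromide
Product: 21 (4R)-4-benzyl-3-[(2R,4E)-5,9-dimethyl-2-(prop-1-en-2-yl)deca-4,8-dienoyl]-1,3-oxazolidin-2-one, via sodium dienolate 20 (not isolated)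
Conditions: NaN(SiMe3)2 (1.05 equiv), THF, −78 °C; then 19, −78 → −40 °C
Reagents that add atoms: none
Why: Evans alkylation of a dienolate: γ-deprotonation gives the chelated Z-dienolate 20, which reacts with geranyl bromide at the α-carbon (deconjugative alkylation) on the face away from the benzyl group, so the (R)-auxiliary sets the (2R) centre (the future C7) and the isopropenyl group is formed in the same step.

Step 10
Reactants: 21 (4R)-4-benzyl-3-[(2R,4E)-5,9-dimethyl-2-(prop-1-en-2-yl)deca-4,8-dienoyl]-1,3-oxazolidin-2-one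
Product: 22 (2R,4E)-5,9-dimethyl-2-(prop-1-en-2-yl)deca-4,8-dien-1-ol
Conditions: LiBH4, MeOH (1 equiv), Et2O, 0 °C
Reagents that add atoms: none
Why: Reductive cleavage of the imide with LiBH4 should give the primary alcohol and return the auxiliary, under conditions not basic enough to epimerise the allylic stereocentre or to move the double bond into conjugation.

Step 11
Reactants: 22 (2R,4E)-5,9-dimethyl-2-(prop-1-en-2-yl)deca-4,8-dien-1-ol
Product: 23 (2R,4E)-5,9-dimethyl-2-(prop-1-en-2-yl)deca-4,8-dien-1-yl trifluoromethanesulfonate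
Conditions: Tf2O, 2,6-lutidine, CH2Cl2, −78 °C; cold filtration, use at once
Reagents that add atoms: trifluoromethanesulfonic anhydride, O=S(=O)(OS(=O)(=O)C(F)(F)F)C(F)(F)F
Why: Triflation of the primary alcohol with triflic anhydride and a hindered pyridine base at −78 °C should give a sulfonate reactive enough for SN2 displacement at a β-branched carbon, and it is used without storage.

Step 12
Reactants: 14 [3,4-bis(tert-butyldimethylsilyloxy)phenyl][2,4,6-trihydroxy-3,5-bis(3-methylbut-2-enyl)phenyl]methanone; 23 (2R,4E)-5,9-dimethyl-2-(prop-1-en-2-yl)deca-4,8-dien-1-yl trifluoromethanesulfonate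
Product: 25 (4R)-2-[3,4-bis(tert-butyldimethylsilyloxy)benzoyl]-4-[(2S,4E)-5,9-dimethyl-2-(prop-1-en-2-yl)deca-4,8-dienyl]-3,5-dihydroxy-4,6-bis(3-methylbut-2-enyl)cyclohexa-2,5-dien-1-one, via trilithium phenoxide 24 (not isolated)
Conditions: LiN(SiMe3)2 (3 equiv), THF, 0 °C; then 23, 0 °C → rt; chromatography on SiO2
Reagents that add atoms: none
Why: Alkylative dearomatisation: the lithium phenoxide 24 should react through a prenyl-bearing ring carbon with the primary triflate (SN2 at C6, C7 untouched) to create the quaternary C5, and because the two faces of each prenyl-bearing carbon are enantiotopic and the stereocentre of 23 is too remote to tell them apart, no control at C5 is expected, so 25 has to be freed from its C5 epimer by chromatography on silica.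

Step 13
Reactants: 25 (4R)-2-[3,4-bis(tert-butyldimethylsilyloxy)benzoyl]-4-[(2S,4E)-5,9-dimethyl-2-(prop-1-en-2-yl)deca-4,8-dienyl]-3,5-dihydroxy-4,6-bis(3-methylbut-2-enyl)cyclohexa-2,5-dien-1-one
Product: 26 (4S)-2-[3,4-bis(tert-butyldimethylsilyloxy)benzoyl]-4-[(2S,4E)-5,9-dimethyl-2-(prop-1-en-2-yl)deca-4,8-dienyl]-3-hydroxy-5-methoxy-4,6-bis(3-methylbut-2-enyl)cyclohexa-2,5-dien-1-one
Conditions: TMSCHN2, MeOH/toluene, 0 °C
Reagents that add atoms: trimethylsilyldiazomethane, C[Si](C)(C)C=[N+]=[N-]
Why: O-Methylation with trimethylsilyldiazomethane in methanol should take place at the acidic, non-chelated vinylogous acid hydroxyl, whereas the C4 hydroxyl is held in a hydrogen bond to the aroyl carbonyl, and methylation at either oxygen of the vinylogous acid leaves C1 as the β-carbon of an enol ether.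

Step 14
Reactants: 26 (4S)-2-[3,4-bis(tert-butyldimethylsilyloxy)benzoyl]-4-[(2S,4E)-5,9-dimethyl-2-(prop-1-en-2-yl)deca-4,8-dienyl]-3-hydroxy-5-methoxy-4,6-bis(3-methylbut-2-enyl)cyclohexa-2,5-dien-1-one
Product: 29 (1S,5S,7S)-3-[3,4-bis(tert-butyldimethylsilyloxy)benzoyl]-7-[(2E)-3,7-dimethylocta-2,6-dienyl]-4-hydroxy-8,8-dimethyl-1,5-bis(3-methylbut-2-enyl)bicyclo[3.3.1]non-3-ene-2,9-dione, via C8 tertiary cation 27 (not isolated), via C9 oxocarbenium ion 28 (not isolated)
Conditions: HCO2H (neat, degassed), 10–15 °C, short contact time; dilute with cold toluene, concentrate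
Reagents that add atoms: none
Why: Markovnikov protonation of the isopropenyl group by formic acid gives the tertiary C8 cation 27, the electron-rich C1 terminus of the C9 methyl enol ether adds to it to join two fully substituted carbons, and the resulting C9 oxocarbenium ion 28 passes its methyl group to formate to unveil the bridging ketone. The closest known reaction type is the acid-mediated cation–olefin cyclisation of dearomatised prenylated acylphloroglucinol enol ethers to type B bicyclo[3.3.1]nonane triones, in effect a Friedel–Crafts-like alkylation of an enol ether. Ring A (C1, C8, C7, C6, C5, C9) closes as a six-membered ring with the C9=C1 enol double bond inside the ring being formed, most likely through a boat-like array that leaves the geranyl group on C7 pseudo-equatorial. The new stereocentre C1 is fixed by geometry, since the chain hangs from the quaternary C5 and the C6–C7–C8 tether can bridge to C1 only on the face of the flat ring B that C6 occupies, and because C7 (S) was set relative to C5 (S) before the closure the geranyl group comes out endo, on the side of the C2–C4 bridge. The step needs C-alkylation at C1 rather than attack by C3 or by an enol oxygen and it needs the four trisubstituted alkenes to survive: C1 is the only enol ether β-carbon, C3 sits between three carbonyl-type carbons, the C4 hydroxyl is tied up in a hydrogen bond to the aroyl carbonyl, O9 is capped by the methyl group, and protonation of the prenyl and geranyl alkenes is reversible and finds no six-membered carbon trap during a short, cold exposure. Once C1 is quaternary ring B cannot return to a phenol, which drives the closure forward.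

Step 15
Reactants: 29 (1S,5S,7S)-3-[3,4-bis(tert-butyldimethylsilyloxy)benzoyl]-7-[(2E)-3,7-dimethylocta-2,6-dienyl]-4-hydroxy-8,8-dimethyl-1,5-bis(3-methylbut-2-enyl)bicyclo[3.3.1]non-3-ene-2,9-dione
Product: 30 (1S,5S,7S)-3-(3,4-dihydroxybenzoyl)-7-[(2E)-3,7-dimethylocta-2,6-dienyl]-4-hydroxy-8,8-dimethyl-1,5-bis(3-methylbut-2-enyl)bicyclo[3.3.1]non-3-ene-2,9-dione (target)
Conditions: HF·pyridine, pyridine, THF, 0 °C → rt, under argon
Reagents that add atoms: none
Why: Pyridine-buffered HF·pyridine should cleave the two aryl silyl ethers by attack of fluoride at silicon under conditions mild enough for the enolised triketone, the catechol and the four alkenes, and no stereocentre is at risk.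

**Compound list**

1 | phloroglucinol | Oc1cc(O)cc(O)c1 | starting material
2 | 1,3,5-tris(methoxymethoxy)benzene | COCOc1cc(OCOC)cc(OCOC)c1 | intermediate
3 | prenyl bromide (1-bromo-3-methylbut-2-ene) | CC(C)=CCBr | starting material
4 | 2,4,6-tris(methoxymethoxy)phenyllithium | [Li]c1c(OCOC)cc(OCOC)cc1OCOC | intermediate
5 | 1,3,5-tris(methoxymethoxy)-2-(3-methylbut-2-enyl)benzene | COCOc1cc(OCOC)c(CC=C(C)C)c(OCOC)c1 | intermediate
6 | [2,4,6-tris(methoxymethoxy)-3-(3-methylbut-2-enyl)phenyl]lithium | [Li]c1c(OCOC)cc(OCOC)c(CC=C(C)C)c1OCOC | intermediate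
7 | 1,3,5-tris(methoxymethoxy)-2,4-bis(3-methylbut-2-enyl)benzene | COCOc1cc(OCOC)c(CC=C(C)C)c(OCOC)c1CC=C(C)C | intermediate
8 | 3,4-dihydroxybenzoic acid | OC(=O)c1ccc(O)c(O)c1 | starting material
9 | tert-butyldimethylsilyl 3,4-bis(tert-butyldimethylsilyloxy)benzoate | CC(C)(C)[Si](C)(C)OC(=O)c1ccc(O[Si](C)(C)C(C)(C)C)c(O[Si](C)(C)C(C)(C)C)c1 | intermediate
10 | 3,4-bis(tert-butyldimethylsilyloxy)benzoic acid | OC(=O)c1ccc(O[Si](C)(C)C(C)(C)C)c(O[Si](C)(C)C(C)(C)C)c1 | intermediate
11 | 3,4-bis(tert-butyldimethylsilyloxy)benzoyl chloride | ClC(=O)c1ccc(O[Si](C)(C)C(C)(C)C)c(O[Si](C)(C)C(C)(C)C)c1 | intermediate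
12 | [2,4,6-tris(methoxymethoxy)-3,5-bis(3-methylbut-2-enyl)phenyl]lithium | [Li]c1c(OCOC)c(CC=C(C)C)c(OCOC)c(CC=C(C)C)c1OCOC | intermediate
13 | [3,4-bis(tert-butyldimethylsilyloxy)phenyl][2,4,6-tris(methoxymethoxy)-3,5-bis(3-methylbut-2-enyl)phenyl]methanone | COCOc1c(CC=C(C)C)c(OCOC)c(CC=C(C)C)c(OCOC)c1C(=O)c1ccc(O[Si](C)(C)C(C)(C)C)c(O[Si](C)(C)C(C)(C)C)c1 | intermediate
14 | [3,4-bis(tert-butyldimethylsilyloxy)phenyl][2,4,6-trihydroxy-3,5-bis(3-methylbut-2-enyl)phenyl]methanone | Oc1c(CC=C(C)C)c(O)c(CC=C(C)C)c(O)c1C(=O)c1ccc(O[Si](C)(C)C(C)(C)C)c(O[Si](C)(C)C(C)(C)C)c1 | intermediate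
15 | (R)-4-benzyl-1,3-oxazolidin-2-one | O=C1N[C@H](Cc2ccccc2)CO1 | starting material
16 | 3-methylbut-2-enoyl chloride | CC(C)=CC(Cl)=O | starting material
17 | N-lithio derivative of (R)-4-benzyl-1,3-oxazolidin-2-one | [Li]N1[C@H](Cc2ccccc2)COC1=O | intermediate
18 | (4R)-4-benzyl-3-(3-methylbut-2-enoyl)-1,3-oxazolidin-2-one | CC(C)=CC(=O)N1[C@H](Cc2ccccc2)COC1=O | intermediate
19 | geranyl bromide ((2E)-1-bromo-3,7-dimethylocta-2,6-diene) | CC(C)=CCC/C(C)=C/CBr | starting material
20 | sodium (Z)-dienolate of 18 | C=C(C)/C=C(\[O-])N1[C@H](Cc2ccccc2)COC1=O.[Na+] | intermediate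
21 | (4R)-4-benzyl-3-[(2R,4E)-5,9-dimethyl-2-(prop-1-en-2-yl)deca-4,8-dienoyl]-1,3-oxazolidin-2-one | CC(C)=CCC/C(C)=C/C[C@H](C(C)=C)C(=O)N1[C@H](Cc2ccccc2)COC1=O | intermediate
22 | (2R,4E)-5,9-dimethyl-2-(prop-1-en-2-yl)deca-4,8-dien-1-ol | CC(C)=CCC/C(C)=C/C[C@H](C(C)=C)CO | intermediate
23 | (2R,4E)-5,9-dimethyl-2-(prop-1-en-2-yl)deca-4,8-dien-1-yl trifluoromethanesulfonate | CC(C)=CCC/C(C)=C/C[C@H](C(C)=C)COS(=O)(=O)C(F)(F)F | intermediate
24 | trilithium triphenoxide of 14 | [Li+].[Li+].[Li+].[O-]c1c(CC=C(C)C)c([O-])c(CC=C(C)C)c([O-])c1C(=O)c1ccc(O[Si](C)(C)C(C)(C)C)c(O[Si](C)(C)C(C)(C)C)c1 | intermediate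
25 | (4R)-2-[3,4-bis(tert-butyldimethylsilyloxy)benzoyl]-4-[(2S,4E)-5,9-dimethyl-2-(prop-1-en-2-yl)deca-4,8-dienyl]-3,5-dihydroxy-4,6-bis(3-methylbut-2-enyl)cyclohexa-2,5-dien-1-one | CC(C)=CCC/C(C)=C/C[C@H](C(C)=C)C[C@]2(CC=C(C)C)C(O)=C(CC=C(C)C)C(=O)C(C(=O)c3ccc(O[Si](C)(C)C(C)(C)C)c(O[Si](C)(C)C(C)(C)C)c3)=C2O | intermediate
26 | (4S)-2-[3,4-bis(tert-butyldimethylsilyloxy)benzoyl]-4-[(2S,4E)-5,9-dimethyl-2-(prop-1-en-2-yl)deca-4,8-dienyl]-3-hydroxy-5-methoxy-4,6-bis(3-methylbut-2-enyl)cyclohexa-2,5-dien-1-one | CC(C)=CCC/C(C)=C/C[C@H](C(C)=C)C[C@]2(CC=C(C)C)C(OC)=C(CC=C(C)C)C(=O)C(C(=O)c3ccc(O[Si](C)(C)C(C)(C)C)c(O[Si](C)(C)C(C)(C)C)c3)=C2O | intermediate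
27 | C8 tertiary cation from 26 (formate salt) | CC(C)=CCC/C(C)=C/C[C@H]([C+](C)C)C[C@]2(CC=C(C)C)C(OC)=C(CC=C(C)C)C(=O)C(C(=O)c3ccc(O[Si](C)(C)C(C)(C)C)c(O[Si](C)(C)C(C)(C)C)c3)=C2O.O=C[O-] | intermediate
28 | bicyclic C9 O-methyl oxocarbenium ion (formate salt) | CC(C)=CCC/C(C)=C/C[C@H]1C[C@]2(CC=C(C)C)C(=[O+]C)[C@@](CC=C(C)C)(C(=O)C(C(=O)c3ccc(O[Si](C)(C)C(C)(C)C)c(O[Si](C)(C)C(C)(C)C)c3)=C2O)C1(C)C.O=C[O-] | intermediate
29 | (1S,5S,7S)-3-[3,4-bis(tert-butyldimethylsilyloxy)benzoyl]-7-[(2E)-3,7-dimethylocta-2,6-dienyl]-4-hydroxy-8,8-dimethyl-1,5-bis(3-methylbut-2-enyl)bicyclo[3.3.1]non-3-ene-2,9-dione | CC(C)=CCC/C(C)=C/C[C@H]1C[C@]2(CC=C(C)C)C(=O)[C@@](CC=C(C)C)(C(=O)C(C(=O)c3ccc(O[Si](C)(C)C(C)(C)C)c(O[Si](C)(C)C(C)(C)C)c3)=C2O)C1(C)C | intermediate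
30 | (1S,5S,7S)-3-(3,4-dihydroxybenzoyl)-7-[(2E)-3,7-dimethylocta-2,6-dienyl]-4-hydroxy-8,8-dimethyl-1,5-bis(3-methylbut-2-enyl)bicyclo[3.3.1]non-3-ene-2,9-dione | CC(C)=CCC/C(C)=C/C[C@H]1C[C@]2(CC=C(C)C)C(=O)[C@@](CC=C(C)C)(C(=O)C(C(=O)c3ccc(O)c(O)c3)=C2O)C1(C)C | target

**Step count and risks**

Total steps: 15. Longest linear sequence: 9 steps (1, 2, 3, 6, 7, 12, 13, 14, 15 from phloroglucinol).

Steps most likely to fail:

1. Step 14 (ring A closure). What may go wrong: protonation of the trisubstituted prenyl and geranyl alkenes competes with protonation of the isopropenyl group and leads to oxygen-terminated pyran formation or to polyene cyclisation inside the geranyl chain, and the C8 cation may be captured by the C4 enol oxygen in place of C1. Fallback: the same C8 cation is made by ionising a tertiary C8–O bond with a catalytic Lewis acid in an aprotic medium, so that no alkene has to be protonated. It sets out from alcohol 22. Mukaiyama hydration (Co(acac)2 cat., PhSiH3, O2, THF/i-PrOH), which should prefer the 1,1-disubstituted alkene to the trisubstituted ones, would give (2S,4E)-2-(2-hydroxypropan-2-yl)-5,9-dimethyldeca-4,8-dien-1-ol F1. Triflation of the primary hydroxyl (Tf2O, 2,6-lutidine, CH2Cl2, −78 °C), followed in the same flask by TESOTf on the tertiary hydroxyl, would give (2S,4E)-5,9-dimethyl-2-[2-(triethylsilyloxy)propan-2-yl]deca-4,8-dien-1-yl trifluoromethanesulfonate F2. Alkylative dearomatisation of 14 with F2 under the conditions of step 12 would give the C8 triethylsilyloxy analogue of 25 F3, after separation from its C5 epimer F4. Methylation as in step 13 would give the C9 methyl enol ether F5. Bi(OTf)3 (cat.) in CH2Cl2 at −40 °C should then ionise the tertiary silyl ether (a dehydrative Friedel–Crafts-type alkylation of an enol ether by a tertiary carbinol derivative), C1 closes ring A as in step 14, and the route is rejoined at 29.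

2. Step 12 (alkylative dearomatisation). What may go wrong: oxygen alkylation of the phenoxide and elimination or ionisation of the β-branched triflate outrun the slow carbon alkylation at a substituted ring carbon, and there is no control over which enantiotopic face reacts, so a substantial part of the alkylated material is expected to have the wrong C5 configuration. Fallback: the C5–C6 bond is made on the aromatic ring with an aryllithium, and the quaternary centre is then created by dearomatising prenylation, for which a far more reactive allylic electrophile serves. It sets out from 5. Ring lithiation (n-BuLi, THF, 0 °C, aryllithium 6) and SN2 alkylation with triflate 23 should give 1,3,5-tris(methoxymethoxy)-2-[(2S,4E)-5,9-dimethyl-2-(prop-1-en-2-yl)deca-4,8-dienyl]-4-(3-methylbut-2-enyl)benzene F6. A further lithiation and acylation with 11 as in step 6 would give the tris(MOM) aryl ketone F7. Cleavage of the MOM ethers as in step 7 would give the alkyl prenyl aroylphloroglucinol F8. Carbon prenylation of its lithium phenoxide with 3 (LiN(SiMe3)2, toluene/THF, 0 °C) at the chain-bearing carbon rejoins the route at 25. It would have to be separated from the C5 epimer of 25 F9, which comes from attack on the other face of the same carbon, and from the gem-diprenyl regioisomer of 25 F10, which comes from prenylation at the prenyl-bearing ring carbon. The fallback trades the reactivity problem for a selectivity problem.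

3. Step 6 (aryl ketone formation). What may go wrong: incomplete acylation of the hindered aryllithium by the acid chloride, or a second addition to the ketone. Fallback: carbonyl addition followed by oxidation. It sets out from 11 and 7. Reduction of 11 with LiAlH(Ot-Bu)3 (THF, −78 °C) would give 3,4-bis(tert-butyldimethylsilyloxy)benzaldehyde F11. Aryllithium 12 (from 7 as in step 6) should add to it at −78 °C to give racemic [3,4-bis(tert-butyldimethylsilyloxy)phenyl][2,4,6-tris(methoxymethoxy)-3,5-bis(3-methylbut-2-enyl)phenyl]methanol F12. Dess–Martin periodinane (NaHCO3, CH2Cl2, rt) would oxidise this to 13, where the route is rejoined.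

**Further compounds**

F1 | step 14 | (2S,4E)-2-(2-hydroxypropan-2-yl)-5,9-dimethyldeca-4,8-dien-1-ol | CC(C)=CCC/C(C)=C/C[C@H](C(C)(C)O)CO
F2 | step 14 | (2S,4E)-5,9-dimethyl-2-[2-(triethylsilyloxy)propan-2-yl]deca-4,8-dien-1-yl trifluoromethanesulfonate | CC(C)=CCC/C(C)=C/C[C@H](C(C)(C)O[Si](CC)(CC)CC)COS(=O)(=O)C(F)(F)F
F3 | step 14 | C8 triethylsilyloxy analogue of 25 (side chain 2-[2-(triethylsilyloxy)propan-2-yl] in place of 2-isopropenyl) | CC(C)=CCC/C(C)=C/C[C@H](C(C)(C)O[Si](CC)(CC)CC)C[C@]2(CC=C(C)C)C(O)=C(CC=C(C)C)C(=O)C(C(=O)c3ccc(O[Si](C)(C)C(C)(C)C)c(O[Si](C)(C)C(C)(C)C)c3)=C2O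
F4 | step 14 | C5 epimer of F3 | CC(C)=CCC/C(C)=C/C[C@H](C(C)(C)O[Si](CC)(CC)CC)C[C@@]2(CC=C(C)C)C(O)=C(CC=C(C)C)C(=O)C(C(=O)c3ccc(O[Si](C)(C)C(C)(C)C)c(O[Si](C)(C)C(C)(C)C)c3)=C2O
F5 | step 14 | C9 methyl enol ether of F3 | CC(C)=CCC/C(C)=C/C[C@H](C(C)(C)O[Si](CC)(CC)CC)C[C@]2(CC=C(C)C)C(OC)=C(CC=C(C)C)C(=O)C(C(=O)c3ccc(O[Si](C)(C)C(C)(C)C)c(O[Si](C)(C)C(C)(C)C)c3)=C2O
F6 | step 12 | 1,3,5-tris(methoxymethoxy)-2-[(2S,4E)-5,9-dimethyl-2-(prop-1-en-2-yl)deca-4,8-dienyl]-4-(3-methylbut-2-enyl)benzene | CC(C)=CCC/C(C)=C/C[C@H](C(C)=C)Cc1c(OCOC)cc(OCOC)c(CC=C(C)C)c1OCOC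
F7 | step 12 | [3,4-bis(tert-butyldimethylsilyloxy)phenyl]{3-[(2S,4E)-5,9-dimethyl-2-(prop-1-en-2-yl)deca-4,8-dienyl]-2,4,6-tris(methoxymethoxy)-5-(3-methylbut-2-enyl)phenyl}methanone | CC(C)=CCC/C(C)=C/C[C@H](C(C)=C)Cc1c(OCOC)c(C(=O)c2ccc(O[Si](C)(C)C(C)(C)C)c(O[Si](C)(C)C(C)(C)C)c2)c(OCOC)c(CC=C(C)C)c1OCOC
F8 | step 12 | [3,4-bis(tert-butyldimethylsilyloxy)phenyl]{3-[(2S,4E)-5,9-dimethyl-2-(prop-1-en-2-yl)deca-4,8-dienyl]-2,4,6-trihydroxy-5-(3-methylbut-2-enyl)phenyl}methanone | CC(C)=CCC/C(C)=C/C[C@H](C(C)=C)Cc1c(O)c(C(=O)c2ccc(O[Si](C)(C)C(C)(C)C)c(O[Si](C)(C)C(C)(C)C)c2)c(O)c(CC=C(C)C)c1O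
F9 | step 12 | C5 epimer of 25, (4S)-2-[3,4-bis(tert-butyldimethylsilyloxy)benzoyl]-4-[(2S,4E)-5,9-dimethyl-2-(prop-1-en-2-yl)deca-4,8-dienyl]-3,5-dihydroxy-4,6-bis(3-methylbut-2-enyl)cyclohexa-2,5-dien-1-one | CC(C)=CCC/C(C)=C/C[C@H](C(C)=C)C[C@@]2(CC=C(C)C)C(O)=C(CC=C(C)C)C(=O)C(C(=O)c3ccc(O[Si](C)(C)C(C)(C)C)c(O[Si](C)(C)C(C)(C)C)c3)=C2O
F10 | step 12 | gem-diprenyl regioisomer of 25 (both prenyl groups on the ring quaternary carbon, side chain on the enol carbon) | CC(C)=CCC/C(C)=C/C[C@H](C(C)=C)CC1=C(O)C(CC=C(C)C)(CC=C(C)C)C(O)=C(C(=O)c2ccc(O[Si](C)(C)C(C)(C)C)c(O[Si](C)(C)C(C)(C)C)c2)C1=O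
F11 | step 6 | 3,4-bis(tert-butyldimethylsilyloxy)benzaldehyde | O=Cc1ccc(O[Si](C)(C)C(C)(C)C)c(O[Si](C)(C)C(C)(C)C)c1
F12 | step 6 | racemic [3,4-bis(tert-butyldimethylsilyloxy)phenyl][2,4,6-tris(methoxymethoxy)-3,5-bis(3-methylbut-2-enyl)phenyl]methanol | COCOc1c(CC=C(C)C)c(OCOC)c(CC=C(C)C)c(OCOC)c1C(O)c1ccc(O[Si](C)(C)C(C)(C)C)c(O[Si](C)(C)C(C)(C)C)c1
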